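Everything hinges on breaking the C5–C6 bond. In the target C6 belongs to two rings: it is the oxygen-bearing sp3 carbon of the five-membered C6–C7=C11–C12(=O)–O lactone and the neighbour of the E-configured C4=C5 double bond inside the ten-membered carbocycle. Retrosynthetically C6 therefore becomes an aldehyde held cis to a C12 ester across C7=C11, a unit that a 2-silylfuran releases on photooxygenation. In one operation a Ni/Cr-mediated alkenyl iodide–aldehyde addition makes C5–C6, closes the carbocycle, creates the C6 stereocentre and triggers lactonisation. The cyclisation precursor is an open chain with an E-iodoalkene at one end, the C1 ketone and silylated C8/C10 carbinols in the middle, and the formyl acrylate silyl ester at the other end.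

Key step: step 15

Numbering: germacranolide numbers are used. C1 is the ketone, C2 and C3 are methylenes, C4=C5 carries methyl C15, C6 is the lactone carbinol, C7=C11 is the butenolide olefin, C8 is the methacrylate carbinol, C9 is a methylene, C10 is the tertiary acetate carbon with methyl C14, C12 is the lactone carbonyl and C13 is the acetoxymethyl carbon. The target is 4E,6R,8S,10R.

Abbreviation: Fu = 5-(tert-butyldimethylsilyl)-4-[(tert-butyldimethylsilyloxy)methyl]furan-3-yl, in which furan C3 = C7, C2–H = C6, C4 = C11 and C5 = C12.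

Assumption: the (R,R) bis(oxazoline) ligand is taken to give the R carbinol, because the (S,S) ligand is known to give S carbinols from methyl pyruvate. A wrong assignment would show up at the γ-lactone stage as the cis instead of the trans isomer and would be cured by exchanging the ligand enantiomer.

Protecting groups: the silyl ethers are graded (secondary TES on O8, tertiary TES on O10, primary TBS on O13). O8 can therefore be freed and acylated alone, and both acetates enter together in the last step.

Step 1
Reactants: 1 3-furanmethanol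
Product: 2 3-[(tert-butyldimethylsilyloxy)methyl]furan
Conditions: TBSCl, imidazole, DMF, 0 °C to rt
Reagents that add atoms: tert-butyldimethylsilyl chloride, CC(C)(C)[Si](C)(C)Cl
Why: Routine imidazole-promoted O-silylation of a primary alcohol, which parks on oxygen the silyl group that the next step moves to carbon.

Step 2
Reactants: 2 3-[(tert-butyldimethylsilyloxy)methyl]furan
Product: 4 2-(tert-butyldimethylsilyl)-3-furanmethanol, via 2-lithiofuran 3 (not isolated)
Conditions: n-BuLi, HMPA, THF, −78 °C to rt; aq NH4Cl
Reagents that add atoms: none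
Why: The silyloxymethyl group steers lithiation to the neighbouring α-carbon and the carbanion then takes silicon from oxygen in a 1,4 O-to-C shift (retro-Brook rearrangement) that is established for 3-(silyloxymethyl)furans, so silicon marks the future C12.

Step 3
Reactants: 4 2-(tert-butyldimethylsilyl)-3-furanmethanol; 5 N-methoxy-N-methylacetamide
Product: 7 4-acetyl-2-(tert-butyldimethylsilyl)-3-(hydroxymethyl)furan, via C4,O-dilithio species 6 (not isolated)
Conditions: n-BuLi (2.2 equiv), DME, 0 °C; 5, −78 to 0 °C; aq NH4Cl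
Reagents that add atoms: none
Why: With C2 blocked by silicon the lithium alkoxide directs the second deprotonation to C4 (directed ortho-metalation, best in DME), and acylation by the Weinreb amide stops at the ketone because the chelated tetrahedral adduct survives until the quench.

Step 4
Reactants: 7 4-acetyl-2-(tert-butyldimethylsilyl)-3-(hydroxymethyl)furan
Product: 8 methyl ketone Fu–C(=O)CH3
Conditions: TBSCl, imidazole, CH2Cl2, rt
Reagents that add atoms: tert-butyldimethylsilyl chloride, CC(C)(C)[Si](C)(C)Cl
Why: Standard silyl ether formation that removes the acidic hydroxyl and its hemiketal equilibrium with the ketone before enol silane formation.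

Step 5
Reactants: 8 methyl ketone Fu–C(=O)CH3
Product: 9 enol silane Fu–C(OSiMe3)=CH2
Conditions: TMSOTf, Et3N, CH2Cl2, 0 °C
Reagents that add atoms: trimethylsilyl triflate, C[Si](C)(C)OS(=O)(=O)C(F)(F)F
Why: Soft enolisation of an aryl-type methyl ketone with a silyl triflate and a tertiary amine gives the only possible enol silane, since the furan side has no α-hydrogen.

Step 6
Reactants: 9 enol silane Fu–C(OSiMe3)=CH2; 10 methyl pyruvate
Product: 12 methyl (2R)-2-hydroxy-2-methyl-4-oxo-4-Fu-butanoate, via O-trimethylsilyl aldol adduct 11 (not isolated)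
Conditions: Cu(OTf)2 (10 mol %), (R,R)-t-Bu-box (11 mol %), THF, −78 °C; 1 M HCl, THF, 0 °C, brief
Reagents that add atoms: none
Why: Catalytic enantioselective Mukaiyama aldol addition in which methyl pyruvate binds through both carbonyl oxygens to the square-planar divalent copper bis(oxazoline) complex, the tert-butyl groups shield one ketone face and the enol silane attacks the other, which with the (R,R) ligand should create C10 as R, while brief acid removes only the labile tertiary trimethylsilyl ether.

Step 7
Reactants: 12 methyl (2R)-2-hydroxy-2-methyl-4-oxo-4-Fu-butanoate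
Product: 14 (3R,5S)-3-hydroxy-3-methyl-5-Fu-dihydrofuran-2(3H)-one (hydroxyl trans to Fu), via diol ester 13 (not isolated)
Conditions: (R)-Me-CBS (0.3 equiv), BH3·SMe2 (2.5 equiv), THF, −30 °C; MeOH; PPTS (cat.), CH2Cl2, rt
Reagents that add atoms: none
Why: Corey–Bakshi–Shibata reduction with the flat furyl ring as the large and the CH2 arm as the small substituent should set C8 as S under catalyst control, and the γ-hydroxy ester then lactonises under mild acid to the trans lactone, whose chromatographic separation from the cis isomer removes the products of any stereochemical leakage in steps 6 and 7.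

Step 8
Reactants: 14 (3R,5S)-3-hydroxy-3-methyl-5-Fu-dihydrofuran-2(3H)-one
Product: 15 (2R,4S)-2,4-dihydroxy-N-methoxy-N,2-dimethyl-4-Fu-butanamide
Conditions: MeONHMe·HCl, AlMe3, CH2Cl2, 0 °C to rt; aq potassium sodium tartrate; used without delay
Reagents that add atoms: N,O-dimethylhydroxylamine hydrochloride, CNOC.Cl
Why: Aluminium amide aminolysis of a lactone (Weinreb amidation) opens the C8–O–C1 ring without touching either stereocentre and turns C1 into an acyl donor that accepts exactly one carbon nucleophile.

Step 9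
Reactants: 15 (2R,4S)-2,4-dihydroxy-N-methoxy-N,2-dimethyl-4-Fu-butanamide
Product: 16 (2R,4S)-N-methoxy-N,2-dimethyl-2,4-bis(triethylsilyloxy)-4-Fu-butanamide
Conditions: TESOTf (3 equiv), 2,6-lutidine, CH2Cl2, −78 to 0 °C
Reagents that add atoms: triethylsilyl triflate, CC[Si](CC)(CC)OS(=O)(=O)C(F)(F)F
Why: A silyl triflate with a hindered pyridine base silylates both the secondary and the hindered tertiary hydroxyl at low temperature, which blocks relactonisation and gives two ethers of graded lability for the endgame.

Step 10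
Reactants: 16 (2R,4S)-N-methoxy-N,2-dimethyl-2,4-bis(triethylsilyloxy)-4-Fu-butanamide
Product: 17 (3R,5S)-3-methyl-3,5-bis(triethylsilyloxy)-5-Fu-pentan-2-one
Conditions: MeMgBr, THF, 0 °C; aq NH4Cl
Reagents that add atoms: methylmagnesium bromide, C[Mg]Br
Why: Weinreb ketone synthesis in which the magnesium-chelated tetrahedral adduct prevents a second addition, so C2 enters as a methyl ketone next to the quaternary C10.

Step 11
Reactants: 18 propargyl alcohol
Product: 20 (E)-3-iodo-2-methylprop-2-en-1-ol, via alkenylalane 19 (not isolated)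
Conditions: AlMe3 (3 equiv), Cp2ZrCl2 (0.25 equiv), CH2Cl2, 0 °C to rt; I2, THF, −30 °C
Reagents that add atoms: trimethylaluminium, C[Al](C)C; iodine, [I][I]
Why: Zirconium-catalysed Negishi carboalumination adds methyl and aluminium syn across the alkyne with aluminium at the terminus, and iodinolysis with retention fixes the E geometry that becomes C4=C5.

Step 12
Reactants: 20 (E)-3-iodo-2-methylprop-2-en-1-ol
Product: 21 (E)-3-bromo-1-iodo-2-methylprop-1-ene
Conditions: CBr4, PPh3, CH2Cl2, 0 °C
Reagents that add atoms: carbon tetrabromide, BrC(Br)(Br)Br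
Why: Appel bromination converts the primary allylic alcohol under neutral conditions by SN2 displacement of the oxyphosphonium ion and leaves the alkenyl iodide and its geometry untouched.

Step 13
Reactants: 17 (3R,5S)-3-methyl-3,5-bis(triethylsilyloxy)-5-Fu-pentan-2-one; 21 (E)-3-bromo-1-iodo-2-methylprop-1-ene
Product: 23 (1E,6R,8S)-1-iodo-2,6-dimethyl-6,8-bis(triethylsilyloxy)-8-Fu-oct-1-en-5-one, via lithium enolate 22 (not isolated)
Conditions: LiN(iPr)2 (1.05 equiv), THF, −78 °C; 21 (2 equiv), DMPU, −78 to −30 °C
Reagents that add atoms: none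
Why: Kinetic lithium enolate alkylation in which only C2 carries enolisable hydrogens because C10 is fully substituted, and the unhindered primary allylic bromide reacts by SN2 while the sp2 C–I bond is inert to the enolate, forming C2–C3.

Step 14
Reactants: 23 (1E,6R,8S)-1-iodo-2,6-dimethyl-6,8-bis(triethylsilyloxy)-8-Fu-oct-1-en-5-one
Product: 25 tert-butyldimethylsilyl (Z)-formyl acrylate (C6 aldehyde cis to the C12 silyl ester on C7=C11; 8S,10R; E-iodoalkene), via furan endoperoxide 24 (not isolated)
Conditions: O2, polymer-bound rose bengal, visible light (495 nm cut-off filter), CH2Cl2, −78 °C; Ar purge, warm to rt; filter, concentrate, use crude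
Reagents that add atoms: dioxygen, O=O
Why: Singlet oxygen adds [4+2] across the electron-rich furan far faster than it attacks the iodine-deactivated alkene, and the 2-silyl endoperoxide collapses by migration of silicon from C12 to the peroxide oxygen, the known photooxygenation mode of 2-silylfurans, which gives the silyl ester at C12 and the aldehyde at C6 with the cis geometry inherited from the ring.

Step 15
Reactants: 25 tert-butyldimethylsilyl (Z)-formyl acrylate
Product: 27 (6R,8S,10R)-8,10-bis(triethylsilyloxy)-13-(tert-butyldimethylsilyloxy)-1-oxogermacra-4E,7(11)-dien-12,6-olide, via C6 chromium alkoxide 26 (not isolated)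
Conditions: CrCl2 (15 equiv), NiCl2 (0.15 equiv), 4 Å MS, degassed DMSO/THF (3:1), rt, syringe-pump addition of 25 (final about 1 mM); aq potassium sodium tartrate
Reagents that add atoms: none
Why: Zerovalent nickel generated in situ inserts into the C5–I bond with retention, hands the E-alkenyl group to trivalent chromium, and this species adds 1,2 to the non-enolisable C6 aldehyde to give alkoxide 26, which displaces silanolate from the C12 silyl ester. The closest known reaction types are Nozaki–Hiyama–Kishi alkenyl iodide–aldehyde macrocyclisations to medium rings and alkenylchromium additions to aldehydes carrying a cis ester that lactonise spontaneously to butenolides. The ten-membered carbocycle closes by intramolecular carbonyl addition (C5–C6 bond), helped by three flat units in the chain (E-olefin, ketone, tetrasubstituted olefin), and the butenolide closes 5-exo-trig because the former furan holds C6–O and C12 cis on C7=C11. C6 (R) requires Re-face attack: A(1,3) strain with the C13 CH2OTBS group makes H-8 eclipse C7=C11 and sends C9 to one face, the chromium-bound aldehyde oxygen turns away from branched C8 toward C12, and C5 can then reach C6 only from the face opposite C9 without a syn-pentane fold of the nascent ring. Chemoselectivity for the aldehyde over the C1 ketone and the ester is inherent to alkenylchromium reagents, slow addition at high dilution suppresses oligomers, and silyl ethers instead of esters on O8 and O13 leave no good leaving group γ to the reducible ene-dicarbonyl unit.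

Step 16
Reactants: 27 (6R,8S,10R)-8,10-bis(triethylsilyloxy)-13-(tert-butyldimethylsilyloxy)-1-oxogermacra-4E,7(11)-dien-12,6-olide
Product: 28 (6R,8S,10R)-8-hydroxy-10-triethylsilyloxy-13-(tert-butyldimethylsilyloxy)-1-oxogermacra-4E,7(11)-dien-12,6-olide
Conditions: HF·pyridine buffered with excess pyridine, THF, 0 °C, monitored closely
Reagents that add atoms: none
Why: Graded silyl ether lability lets buffered fluoride cleave the secondary triethylsilyl ether well before the hindered tertiary triethylsilyl ether and the primary tert-butyldimethylsilyl ether, and the near-neutral, alcohol-free medium disfavours both lactone migration from O6 to O8 and ketal formation between O8 and C1.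

Step 17
Reactants: 28 (6R,8S,10R)-8-hydroxy-10-triethylsilyloxy-13-(tert-butyldimethylsilyloxy)-1-oxogermacra-4E,7(11)-dien-12,6-olide
Product: 29 (6R,8S,10R)-8-methacryloyloxy-10-triethylsilyloxy-13-(tert-butyldimethylsilyloxy)-1-oxogermacra-4E,7(11)-dien-12,6-olide
Conditions: methacrylic anhydride, DMAP (0.2 equiv), iPr2NEt, CH2Cl2, 0 °C
Reagents that add atoms: methacrylic anhydride, C=C(C)C(=O)OC(=O)C(C)=C
Why: DMAP-catalysed (Steglich-type) acylation with the anhydride esterifies the only free hydroxyl quickly at low temperature with retention at C8, so the alcohol that could attack C12 is capped at once.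

Step 18
Reactants: 29 (6R,8S,10R)-8-methacryloyloxy-10-triethylsilyloxy-13-(tert-butyldimethylsilyloxy)-1-oxogermacra-4E,7(11)-dien-12,6-olide
Product: 30 (6R,8S,10R)-10,13-dihydroxy-8-methacryloyloxy-1-oxogermacra-4E,7(11)-dien-12,6-olide
Conditions: HF·pyridine (excess, unbuffered), THF, 0 °C to rt
Reagents that add atoms: none
Why: Unbuffered hydrogen fluoride–pyridine removes the two remaining silyl ethers by Si–F bond formation under mildly acidic conditions that the esters, the butenolide and the olefins tolerate.

Step 19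
Reactants: 30 (6R,8S,10R)-10,13-dihydroxy-8-methacryloyloxy-1-oxogermacra-4E,7(11)-dien-12,6-olide
Product: 32 (6R,8S,10R)-10,13-diacetoxy-8-methacryloyloxy-1-oxogermacra-4E,7(11)-dien-12,6-olide (CNP0115165.1), via C13 monoacetate 31 (not isolated)
Conditions: Ac2O (excess), DMAP (2 equiv), CH2Cl2, rt
Reagents that add atoms: acetic anhydride, CC(=O)OC(C)=O
Why: DMAP-mediated acetylation through the N-acetylpyridinium ion esterifies the primary C13 hydroxyl at once and the hindered tertiary C10 α-ketol hydroxyl on longer exposure, and it avoids the Lewis or Brønsted acids that could trigger a transannular Prins reaction between the C1 ketone and C4=C5.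

Compound list
1 | 3-furanmethanol | OCc1ccoc1 | starting material
2 | 3-[(tert-butyldimethylsilyloxy)methyl]furan | CC(C)(C)[Si](C)(C)OCc1ccoc1 | intermediate
3 | 2-lithio-3-[(tert-butyldimethylsilyloxy)methyl]furan (not isolated) | [Li]c1occc1CO[Si](C)(C)C(C)(C)C | intermediate
4 | 2-(tert-butyldimethylsilyl)-3-furanmethanol | OCc1ccoc1[Si](C)(C)C(C)(C)C | intermediate
5 | N-methoxy-N-methylacetamide | CC(=O)N(C)OC | starting material
6 | C4,O-dilithio derivative of 4 (not isolated) | [Li]OCc1c([Li])coc1[Si](C)(C)C(C)(C)C | intermediate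
7 | 4-acetyl-2-(tert-butyldimethylsilyl)-3-(hydroxymethyl)furan | CC(=O)c1coc([Si](C)(C)C(C)(C)C)c1CO | intermediate
8 | methyl ketone Fu–C(=O)CH3 | CC(=O)c1coc([Si](C)(C)C(C)(C)C)c1CO[Si](C)(C)C(C)(C)C | intermediate
9 | enol silane Fu–C(OSiMe3)=CH2 | C=C(O[Si](C)(C)C)c1coc([Si](C)(C)C(C)(C)C)c1CO[Si](C)(C)C(C)(C)C | intermediate
10 | methyl pyruvate | COC(=O)C(C)=O | starting material
11 | methyl (2R)-2-methyl-4-oxo-2-(trimethylsilyloxy)-4-Fu-butanoate (not isolated) | COC(=O)[C@](C)(O[Si](C)(C)C)CC(=O)c1coc([Si](C)(C)C(C)(C)C)c1CO[Si](C)(C)C(C)(C)C | intermediate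
12 | methyl (2R)-2-hydroxy-2-methyl-4-oxo-4-Fu-butanoate | COC(=O)[C@](C)(O)CC(=O)c1coc([Si](C)(C)C(C)(C)C)c1CO[Si](C)(C)C(C)(C)C | intermediate
13 | methyl (2R,4S)-2,4-dihydroxy-2-methyl-4-Fu-butanoate (not isolated) | COC(=O)[C@](C)(O)C[C@H](O)c1coc([Si](C)(C)C(C)(C)C)c1CO[Si](C)(C)C(C)(C)C | intermediate
14 | (3R,5S)-3-hydroxy-3-methyl-5-Fu-dihydrofuran-2(3H)-one, hydroxyl trans to Fu | O=C1O[C@H](c2coc([Si](C)(C)C(C)(C)C)c2CO[Si](C)(C)C(C)(C)C)C[C@@]1(C)O | intermediate
15 | (2R,4S)-2,4-dihydroxy-N-methoxy-N,2-dimethyl-4-Fu-butanamide | CON(C)C(=O)[C@](C)(O)C[C@H](O)c1coc([Si](C)(C)C(C)(C)C)c1CO[Si](C)(C)C(C)(C)C | intermediate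
16 | (2R,4S)-N-methoxy-N,2-dimethyl-2,4-bis(triethylsilyloxy)-4-Fu-butanamide | CON(C)C(=O)[C@](C)(O[Si](CC)(CC)CC)C[C@H](O[Si](CC)(CC)CC)c1coc([Si](C)(C)C(C)(C)C)c1CO[Si](C)(C)C(C)(C)C | intermediate
17 | (3R,5S)-3-methyl-3,5-bis(triethylsilyloxy)-5-Fu-pentan-2-one | CC(=O)[C@](C)(O[Si](CC)(CC)CC)C[C@H](O[Si](CC)(CC)CC)c1coc([Si](C)(C)C(C)(C)C)c1CO[Si](C)(C)C(C)(C)C | intermediate
18 | propargyl alcohol | C#CCO | starting material
19 | (E)-alkenyl(dimethyl)alane as its O-dimethylaluminium alkoxide (not isolated) | C[Al](C)OC/C(C)=C/[Al](C)C | intermediate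
20 | (E)-3-iodo-2-methylprop-2-en-1-ol | OC/C(C)=C/I | intermediate
21 | (E)-3-bromo-1-iodo-2-methylprop-1-ene | BrC/C(C)=C/I | intermediate
22 | C1–C2 lithium enolate of 17 (not isolated) | C=C(O[Li])[C@](C)(O[Si](CC)(CC)CC)C[C@H](O[Si](CC)(CC)CC)c1coc([Si](C)(C)C(C)(C)C)c1CO[Si](C)(C)C(C)(C)C | intermediate
23 | (1E,6R,8S)-1-iodo-2,6-dimethyl-6,8-bis(triethylsilyloxy)-8-Fu-oct-1-en-5-one | I/C=C(C)/CCC(=O)[C@](C)(O[Si](CC)(CC)CC)C[C@H](O[Si](CC)(CC)CC)c1coc([Si](C)(C)C(C)(C)C)c1CO[Si](C)(C)C(C)(C)C | intermediate
24 | furan endoperoxide of 23 (2,3,7-trioxabicyclo[2.2.1]hept-5-ene, bridgeheads C6 and C12 as a mixture of faces; not isolated) | I/C=C(C)/CCC(=O)[C@](C)(O[Si](CC)(CC)CC)C[C@H](O[Si](CC)(CC)CC)C1=C(CO[Si](C)(C)C(C)(C)C)C2([Si](C)(C)C(C)(C)C)OOC1O2 | intermediate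
25 | tert-butyldimethylsilyl (Z)-formyl acrylate: C6 aldehyde on C7, C13 CH2OTBS and C12 silyl ester on C11, 8S,10R, E-iodoalkene (used crude) | I/C=C(C)/CCC(=O)[C@](C)(O[Si](CC)(CC)CC)C[C@H](O[Si](CC)(CC)CC)/C(C=O)=C(\CO[Si](C)(C)C(C)(C)C)C(=O)O[Si](C)(C)C(C)(C)C | intermediate
26 | ten-membered (6R,8S,10R) C6 dichlorochromium alkoxide, C12 silyl ester still open and cis to C6 (not isolated) | CC[Si](CC)(CC)O[C@H]1C[C@@](C)(O[Si](CC)(CC)CC)C(=O)CC/C(C)=C/[C@@H](O[Cr](Cl)Cl)/C1=C(/CO[Si](C)(C)C(C)(C)C)C(=O)O[Si](C)(C)C(C)(C)C | intermediate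
27 | (6R,8S,10R)-8,10-bis(triethylsilyloxy)-13-(tert-butyldimethylsilyloxy)-1-oxogermacra-4E,7(11)-dien-12,6-olide | CC[Si](CC)(CC)O[C@H]1C[C@@](C)(O[Si](CC)(CC)CC)C(=O)CC/C(C)=C/[C@H]2OC(=O)C(CO[Si](C)(C)C(C)(C)C)=C12 | intermediate
28 | (6R,8S,10R)-8-hydroxy-10-triethylsilyloxy-13-(tert-butyldimethylsilyloxy)-1-oxogermacra-4E,7(11)-dien-12,6-olide | O[C@H]1C[C@@](C)(O[Si](CC)(CC)CC)C(=O)CC/C(C)=C/[C@H]2OC(=O)C(CO[Si](C)(C)C(C)(C)C)=C12 | intermediate
29 | (6R,8S,10R)-8-methacryloyloxy-10-triethylsilyloxy-13-(tert-butyldimethylsilyloxy)-1-oxogermacra-4E,7(11)-dien-12,6-olide | C=C(C)C(=O)O[C@H]1C[C@@](C)(O[Si](CC)(CC)CC)C(=O)CC/C(C)=C/[C@H]2OC(=O)C(CO[Si](C)(C)C(C)(C)C)=C12 | intermediate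
30 | (6R,8S,10R)-10,13-dihydroxy-8-methacryloyloxy-1-oxogermacra-4E,7(11)-dien-12,6-olide | C=C(C)C(=O)O[C@H]1C[C@@](C)(O)C(=O)CC/C(C)=C/[C@H]2OC(=O)C(CO)=C12 | intermediate
31 | (6R,8S,10R)-13-acetoxy-10-hydroxy-8-methacryloyloxy-1-oxogermacra-4E,7(11)-dien-12,6-olide (not isolated) | C=C(C)C(=O)O[C@H]1C[C@@](C)(O)C(=O)CC/C(C)=C/[C@H]2OC(=O)C(COC(C)=O)=C12 | intermediate
32 | (6R,8S,10R)-10,13-diacetoxy-8-methacryloyloxy-1-oxogermacra-4E,7(11)-dien-12,6-olide, CNP0115165.1 | C=C(C)C(=O)O[C@H]1C[C@@](C)(OC(C)=O)C(=O)CC/C(C)=C/[C@H]2OC(=O)C(COC(C)=O)=C12 | target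

Total step count: 19. Longest linear sequence: 17 (steps 1–10 and 13–19, from 3-furanmethanol).

Steps most likely to fail

Step 15 (ring closure).
- What may go wrong: electron transfer from divalent chromium to the ene-dicarbonyl unit ahead of C–I activation, loss or O-to-O shift of the silyl ester before the addition, oligomerisation, and insufficient facial bias at C6.
- Fallback: it replaces the transient silyl ester by an isolable substrate and substrate control by reagent control. It sets out from 25, which on stirring with wet THF and silica gel should hydrolyse and close to the γ-hydroxybutenolide F1 (lactol epimers, purified by chromatography). Alkylation of its ring-opened carboxylate (MeI, K2CO3, DMF, 0 °C) should give the methyl (Z)-formyl acrylate F2. This ester is purified and then cyclised with CrCl2/NiCl2 in the presence of a stoichiometric chiral oxazoline–sulfonamide ligand and Et3N in THF at high dilution, both ligand enantiomers being tried. The C6 alkoxide lactonises with loss of methoxide and the sequence rejoins the route at 27.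

Step 13 (C2–C3 alkylation).
- What may go wrong: proton exchange between enolate and product (double alkylation), sluggish reaction of the hindered enolate, or silyl migration from O10 to the enolate oxygen.
- Fallback: it uses an aza-enolate. From 17, condensation with Me2NNH2 (cat. AcOH, EtOH, warm) should give the N,N-dimethylhydrazone F3. Deprotonation at C2 (LiN(iPr)2, THF, 0 °C) and alkylation with 21 at −78 °C should give the monoalkylated hydrazone F4. Hydrolysis with aq Cu(OAc)2 in THF returns ketone 23.

Step 16 (unveiling O8).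
- What may go wrong: incomplete discrimination between the three silyl ethers, lactone migration from O6 to O8, or transannular hemiketal formation of the free C8 hydroxyl with C1.
- Fallback: it moves the C8 acylation in front of the ring closure, so that a free C8 hydroxyl never coexists with the lactone. From 23, buffered HF·pyridine should give the acyclic C8 alcohol F5, and methacrylic anhydride/DMAP its methacrylate F6. Photooxygenation as in step 14 should then give the C8-methacrylate formyl acrylate silyl ester F7. Ring closure as in step 15 delivers 29 directly, at the price of an allylic ester γ to C12 during exposure to CrCl2.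

Further compounds
F1 | step 15 | γ-hydroxybutenolide (C6 lactol epimers) carrying the 8S,10R bis-TES chain and the E-iodoalkene | I/C=C(C)/CCC(=O)[C@](C)(O[Si](CC)(CC)CC)C[C@H](O[Si](CC)(CC)CC)C1=C(CO[Si](C)(C)C(C)(C)C)C(=O)OC1O
F2 | step 15 | methyl (Z)-formyl acrylate, methyl ester analogue of 25 | I/C=C(C)/CCC(=O)[C@](C)(O[Si](CC)(CC)CC)C[C@H](O[Si](CC)(CC)CC)/C(C=O)=C(\CO[Si](C)(C)C(C)(C)C)C(=O)OC
F3 | step 13 | N,N-dimethylhydrazone of 17 (NMe2 anti to C10) | C/C(=N\N(C)C)[C@](C)(O[Si](CC)(CC)CC)C[C@H](O[Si](CC)(CC)CC)c1coc([Si](C)(C)C(C)(C)C)c1CO[Si](C)(C)C(C)(C)C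
F4 | step 13 | N,N-dimethylhydrazone of 23 | I/C=C(C)/CC/C(=N\N(C)C)[C@](C)(O[Si](CC)(CC)CC)C[C@H](O[Si](CC)(CC)CC)c1coc([Si](C)(C)C(C)(C)C)c1CO[Si](C)(C)C(C)(C)C
F5 | step 16 | acyclic C8 alcohol, (1E,6R,8S)-8-hydroxy-1-iodo-2,6-dimethyl-6-triethylsilyloxy-8-Fu-oct-1-en-5-one | I/C=C(C)/CCC(=O)[C@](C)(O[Si](CC)(CC)CC)C[C@H](O)c1coc([Si](C)(C)C(C)(C)C)c1CO[Si](C)(C)C(C)(C)C
F6 | step 16 | acyclic C8 methacrylate of F5 | I/C=C(C)/CCC(=O)[C@](C)(O[Si](CC)(CC)CC)C[C@H](OC(=O)C(C)=C)c1coc([Si](C)(C)C(C)(C)C)c1CO[Si](C)(C)C(C)(C)C
F7 | step 16 | tert-butyldimethylsilyl (Z)-formyl acrylate with the C8 methacrylate in place | I/C=C(C)/CCC(=O)[C@](C)(O[Si](CC)(CC)CC)C[C@H](OC(=O)C(C)=C)/C(C=O)=C(\CO[Si](C)(C)C(C)(C)C)C(=O)O[Si](C)(C)C(C)(C)C
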